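**Retrosynthetic overview**
1. Target ⇐ ene-dial from the C10/C12 diol; C10 comes from methylenation and hydroboration at C1, and C12 from Morita–Baylis–Hillman hydroxymethylation of the C8=C9 enone ⇐ (E)-cyclonon-5-enone 19.
2. Feature the plan rests on: with C1 as a ketone, ring atoms C1–C2–C3–C4–C5 are a cyclopentane whose C1–C5 bond carries a vinyl group at each end (C9=C8 on C1, C6=C7 on C5). This 3-oxy-1,5-diene is the retron, so 19 ⇐ trans-1,2-divinylcyclopentanol 16 (form C7–C8, break C1–C5).
3. 16 ⇐ vinylmagnesium bromide + 2-methyl-2-vinylcyclopentanone 15 ⇐ cyclopentene 7 (epoxidation, vinyl-cuprate opening, oxidation, C5 methylation).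
4. C1′, C2 and C3 ⇐ (1S,5R)-2-oxabicyclo[3.3.0]oct-6-en-3-one by convex-face lactone alkylation; the butenyl chain is capped to the isopropylidene terminus by cross-metathesis, after the ring epoxidation.
5. Ring order: the cyclopentane is bought as the bicyclic lactone; the nine-membered ring is made from it by four-carbon ring expansion in step 11; no other ring is formed.

Key step: step 11

Assumption: the target is treated as the open hydroxy-dialdehyde (C3–OH and C10 are trans, so no lactol is expected); target numbering (ring C1–C9, formyl carbons C10 on C1 and C12 on C9, C11 = CH2OAc, C1′ = side-chain methine) is used for all intermediates, and 4-iodobut-1-ene is taken as a catalogue compound.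

**Route**

Step 1
Reactants: 1 (1S,5R)-2-oxabicyclo[3.3.0]oct-6-en-3-one; 2 4-iodobut-1-ene
Product: 4 (1S,4S,5S)-4-(but-3-en-1-yl)-2-oxabicyclo[3.3.0]oct-6-en-3-one, via lithium lactone enolate 3 (not isolated)
Conditions: LDA, THF, −78 °C; then 2, DMPU, −78 → −30 °C
Reagents that add atoms: lithium diisopropylamide, CC(C)[N-]C(C)C.[Li+] (supplies the lithium of 3)
Why: Lactone enolate alkylation (SN2) in which the iodide approaches the convex face of the cis-fused bicycle, anti to the cyclopentene carbon on C2, which sets C1′ (S) relative to C2.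

Step 2
Reactants: 4 butenyl lactone
Product: 5 (1S,2S)-2-[(2S)-1-hydroxyhex-5-en-2-yl]cyclopent-3-en-1-ol
Conditions: LiAlH4, THF, 0 °C; Fieser work-up
Reagents that add atoms: none
Why: Hydride reduction of the lactone to the 1,4-diol, which frees C11–OH and C3–OH with the cis C2/C3 relationship fixed by the former ring fusion.

Step 3
Reactants: 5 diol
Product: 6 (1S,2S)-2-[(2S)-1-(4-methoxybenzyloxy)hex-5-en-2-yl]cyclopent-3-en-1-ol
Conditions: NaH (1.0 equiv), PMBCl, Bu4NI (cat.), THF–DMF, 0 °C
Reagents that add atoms: 4-methoxybenzyl chloride, COc1ccc(CCl)cc1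
Why: Williamson etherification in which the primary alkoxide should react in preference to the secondary cyclopentanol, which is flanked by the branched cis C2 substituent.

Step 4
Reactants: 6 PMB ether
Product: 7 tert-butyldimethylsilyl ether of 6 at C3–OH
Conditions: TBSOTf, 2,6-lutidine, CH2Cl2, −78 → 0 °C
Reagents that add atoms: tert-butyldimethylsilyl trifluoromethanesulfonate, CC(C)(C)[Si](C)(C)OS(=O)(=O)C(F)(F)F
Why: Silylation of a hindered secondary alcohol with the silyl triflate, under conditions that leave the PMB ether and both alkenes untouched.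

Step 5
Reactants: 7 cyclopentene
Product: 8 C1–C5 epoxide of 7 with the oxirane oxygen trans to the C2 side chain and the C3 silyl ether
Conditions: mCPBA (1.05 equiv), NaHCO3, CH2Cl2, 0 °C
Reagents that add atoms: 3-chloroperbenzoic acid, OOC(=O)c1cccc(Cl)c1
Why: Prilezhaev epoxidation, in which the cis-disubstituted cyclopentene should react well ahead of the monosubstituted terminal alkene and the peracid approaches the face opposite the two cis substituents on C2 and C3.

Step 6
Reactants: 8 epoxide; 9 2-methylbut-2-ene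
Product: 10 epoxide 8 with the side chain capped as (2S)-1-(4-methoxybenzyloxy)-6-methylhept-5-en-2-yl
Conditions: Grubbs second-generation catalyst (5 mol%), 9 (excess, co-solvent), CH2Cl2, 35 °C
Reagents that add atoms: none
Why: Olefin cross-metathesis of the terminal alkene with 2-methylbut-2-ene installs the isopropylidene terminus only after the ring alkene has been consumed, so the trisubstituted olefin never competes with the epoxidation.

Step 7
Reactants: 10 epoxide; 11 vinylmagnesium bromide
Product: 12 cyclopentanol with C1–OH trans to the new C5 vinyl group (vinyl cis to the C2 side chain and C3–OTBS)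
Conditions: 11 (3 equiv), CuI (20 mol%), THF, −40 → 0 °C; NH4Cl work-up
Reagents that add atoms: none
Why: Copper-catalysed SN2 opening of the epoxide with inversion at C5, the oxirane carbon remote from the branched C2 substituent (attack at C1 would be cis-vicinal to the side chain); the C5 centre is reset in step 9.

Step 8
Reactants: 12 cyclopentanol
Product: 13 2,3-cis-3-silyloxy-5-vinylcyclopentanone (C1 ketone)
Conditions: Dess–Martin periodinane, NaHCO3, CH2Cl2, 0 °C → rt
Reagents that add atoms: none
Why: Dess–Martin oxidation under buffered, non-basic conditions, so that the β-silyloxy ketone does not eliminate and the α-vinyl ketone is not isomerised into conjugation.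

Step 9
Reactants: 13 vinyl ketone
Product: 15 5-methyl-5-vinylcyclopentanone with methyl trans and vinyl cis to the C2 side chain, via lithium dienolate 14 (not isolated)
Conditions: LiHMDS (1.1 equiv), THF, −78 °C; then MeI, DMPU, −78 → −40 °C
Reagents that add atoms: iodomethane, CI; lithium hexamethyldisilazide, C[Si](C)(C)[N-][Si](C)(C)C.[Li+] (supplies the lithium of 14)
Why: Enolate alkylation in which the doubly activated C5–H (α to the carbonyl and allylic) is removed in preference to the hindered C2–H, and the dienolate is methylated at its α-carbon from the face opposite the C2 side chain and the C3 silyl ether, fixing the quaternary C5.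

Step 10
Reactants: 15 methyl vinyl ketone; 11 vinylmagnesium bromide
Product: 16 (1S,2S,3S,5S)-3-(tert-butyldimethylsilyloxy)-2-[(2S)-1-(4-methoxybenzyloxy)-6-methylhept-5-en-2-yl]-5-methyl-1,5-divinylcyclopentan-1-ol
Conditions: 11, anhydrous CeCl3, THF, −78 °C; NH4Cl work-up
Reagents that add atoms: none
Why: Organocerium-type 1,2-addition (Imamoto conditions), which suppresses enolisation toward C2; the vinyl group adds to the carbonyl face anti to the C2 side chain (the face of the small C5 methyl), giving the carbinol with the two vinyl groups trans.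

Step 11
Reactants: 16 trans-1,2-divinylcyclopentanol
Product: 19 (E)-cyclonon-5-enone with C1 ketone and C1′/C2/C3 unchanged, via potassium alkoxide 17 (not isolated), via potassium enolate 18 (not isolated)
Conditions: KH, 18-crown-6, THF, 0 → 25 °C; then AcOH in THF, −78 °C
Reagents that add atoms: potassium hydride, [K+].[H-] (supplies the potassium of 17 and 18)
Why: Deprotonation gives the crown-separated alkoxide, whose weakened C1–C5 bond undergoes a charge-accelerated [3,3] shift through the six-atom array C8=C9–C1–C5–C6=C7, forming C7–C8 as C1–C5 breaks. The closest known reaction type is the anionic oxy-Cope ring expansion of trans-1,2-divinylcycloalkanols to (E)-cycloalk-5-enones. The nine-membered ring is closed by four-carbon ring expansion of the cyclopentane within this sigmatropic transition state, not by an end-to-end cyclisation, and the driving force is enolate formation. No stereocentre is created (C1 and C5 become sp2), and C1′, C2 and C3 are spectators. The step needs E geometry at C5=C6, which the trans arrangement of the vinyl groups secures by allowing a chair-like array with ring carbons C2 and C4 pseudo-equatorial and O⁻ and the C5 methyl pseudo-axial. The enolate is formed only toward C9, and the cold acetic acid quench protonates it before proton transfer to C2 could expel the C3 silyloxy group or epimerise C2.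

Step 12
Reactants: 19 cyclononenone
Product: 21 C1(OTMS)=C9 trimethylsilyl enol ether of 19, via lithium enolate 20 (not isolated)
Conditions: LDA, TMSCl–Et3N (internal quench), THF, −78 °C
Reagents that add atoms: chlorotrimethylsilane, C[Si](C)(C)Cl; lithium diisopropylamide, CC(C)[N-]C(C)C.[Li+] (supplies the lithium of 20)
Why: Kinetic enolisation removes a C9 methylene proton in preference to the hindered C2 methine, and in situ O-silylation traps the enolate before equilibration.

Step 13
Reactants: 21 silyl enol ether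
Product: 22 cyclonona-5,8-dienone (C8=C9 enone cis within the ring and C5=C6 E)
Conditions: Pd(OAc)2 (1.1 equiv), MeCN, rt
Reagents that add atoms: none
Why: Saegusa–Ito oxidation via the palladium enolate and β-hydride elimination toward C8, expected to give the ring-cis enone because a second trans double bond in the nine-membered ring would be prohibitively strained.

Step 14
Reactants: 22 enone
Product: 23 C9-hydroxymethyl enone (C12–OH)
Conditions: 37% aq. HCHO, DMAP (0.3 equiv), THF–H2O, rt
Reagents that add atoms: formaldehyde, C=O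
Why: Morita–Baylis–Hillman reaction of a 2-cycloalkenone with formaldehyde, in which reversible conjugate addition of DMAP at C8, aldol addition of the C9 enolate to formaldehyde and loss of DMAP restore the C8=C9 double bond.

Step 15
Reactants: 23 allylic alcohol
Product: 24 C12 triethylsilyl ether of 23
Conditions: TESCl, imidazole, CH2Cl2, 0 °C
Reagents that add atoms: chlorotriethylsilane, CC[Si](Cl)(CC)CC
Why: Silylation of the primary allylic alcohol, to keep it out of the titanium and borane steps.

Step 16
Reactants: 24 enone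
Product: 25 C1-methylene diene (C10H2=C1–C9=C8)
Conditions: Cp2TiMe2, toluene, 70 °C, dark
Reagents that add atoms: dimethyltitanocene, C[Ti](C)(C1C=CC=C1)C1C=CC=C1
Why: Petasis methylenation, a non-basic titanium-carbene olefination that tolerates hindered, enolisable ketones and so avoids β-elimination of the C3 silyl ether.

Step 17
Reactants: 25 diene
Product: 27 (1R)-C10 primary alcohol, via B-alkyl-9-BBN adduct 26 (not isolated)
Conditions: 9-BBN (1.5 equiv), THF, 0 °C → rt; then NaBO3·4H2O, H2O, rt
Reagents that add atoms: 9-borabicyclo[3.3.1]nonane, B1C2CCCC1CCC2 (boron and bicycle of 26); sodium perborate, [Na+].[O-]OB=O (oxygen of 27)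
Why: Hydroboration–oxidation, in which boron adds to the terminal C10 of the 1,1-disubstituted alkene much faster than to the trisubstituted alkenes; C1 is set by delivery of hydride to the face away from the C2–C1′ bond, which is expected to stand perpendicular to the diene plane to avoid the C9 substituent.

Step 18
Reactants: 27 primary alcohol
Product: 28 C10,C12-bis(triethylsilyl) ether
Conditions: TESCl, imidazole, CH2Cl2, 0 °C
Reagents that add atoms: chlorotriethylsilane, CC[Si](Cl)(CC)CC
Why: Silylation of the primary alcohol, so that C11–OH can be unmasked and acetylated alone.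

Step 19
Reactants: 28 PMB ether
Product: 29 C11 primary alcohol
Conditions: DDQ, CH2Cl2–pH 7 buffer, 0 °C
Reagents that add atoms: none
Why: Oxidative cleavage of the 4-methoxybenzyl ether by DDQ, which leaves the silyl ethers and the isolated trisubstituted alkenes intact under buffered conditions.

Step 20
Reactants: 29 alcohol
Product: 30 C11 acetate
Conditions: Ac2O, pyridine, DMAP (cat.), CH2Cl2, 0 °C → rt
Reagents that add atoms: acetic anhydride, CC(=O)OC(C)=O
Why: Acetylation of the only free hydroxyl.

Step 21
Reactants: 30 bis-TES ether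
Product: 31 C10,C12-diol (C11–OAc and C3–OTBS retained)
Conditions: PPTS (cat.), MeOH–CH2Cl2, 0 °C
Reagents that add atoms: none
Why: Acid-catalysed methanolysis removes the two primary triethylsilyl ethers much faster than the hindered secondary TBS ether, and the acetate is not touched.

Step 22
Reactants: 31 2-ene-1,4-diol
Product: 32 C3-O-TBS ether of the target (C10 and C12 dialdehyde)
Conditions: (COCl)2, DMSO, CH2Cl2, −78 °C; Et3N, −78 → −40 °C; cold pH 7 quench
Reagents that add atoms: none
Why: Swern oxidation, in which both alcohols are activated before base is added, so no hydroxy-aldehyde can close to a lactol, as in known oxidations of 2-ene-1,4-diols to ene-dials; the low temperature protects the epimerisable C1.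

Step 23
Reactants: 32 silyl ether
Product: 33 CNP0284729.1, (1R,2R,3S,5E,8E)-2-[(2S)-1-acetoxy-6-methylhept-5-en-2-yl]-3-hydroxy-5-methylcyclonona-5,8-diene-1,9-dicarbaldehyde (target numbering)
Conditions: HF·pyridine, pyridine, THF, 0 °C → rt
Reagents that add atoms: none
Why: Buffered HF desilylation of the secondary TBS ether under non-basic conditions, which should leave the acetate, the enal and the C1 stereocentre intact.

**Compound list**
1 | (1S,5R)-2-oxabicyclo[3.3.0]oct-6-en-3-one | O=C1C[C@@H]2C=CC[C@@H]2O1 | starting material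
2 | 4-iodobut-1-ene | C=CCCI | starting material
3 | lithium enolate of 1 | [Li]OC1=C[C@@H]2C=CC[C@@H]2O1 | intermediate
4 | (1S,4S,5S)-4-(but-3-en-1-yl)-2-oxabicyclo[3.3.0]oct-6-en-3-one | O=C1[C@@H](CCC=C)[C@@H]2C=CC[C@@H]2O1 | intermediate
5 | (1S,2S)-2-[(2S)-1-hydroxyhex-5-en-2-yl]cyclopent-3-en-1-ol | OC[C@@H](CCC=C)[C@@H]1C=CC[C@@H]1O | intermediate
6 | (1S,2S)-2-[(2S)-1-(4-methoxybenzyloxy)hex-5-en-2-yl]cyclopent-3-en-1-ol | COc1ccc(COC[C@@H](CCC=C)[C@@H]2C=CC[C@@H]2O)cc1 | intermediate
7 | TBS ether of 6 (C3–OTBS cis to the C2 side chain) | COc1ccc(COC[C@@H](CCC=C)[C@@H]2C=CC[C@@H]2O[Si](C)(C)C(C)(C)C)cc1 | intermediate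
8 | C1–C5 epoxide of 7, oxygen trans to the C2 and C3 substituents | COc1ccc(COC[C@@H](CCC=C)[C@H]2[C@@H](O[Si](C)(C)C(C)(C)C)C[C@@H]3O[C@@H]32)cc1 | intermediate
9 | 2-methylbut-2-ene | CC=C(C)C | starting material
10 | epoxide with 6-methylhept-5-en-2-yl side chain | COc1ccc(COC[C@@H](CCC=C(C)C)[C@H]2[C@@H](O[Si](C)(C)C(C)(C)C)C[C@@H]3O[C@@H]32)cc1 | intermediate
11 | vinylmagnesium bromide | C=C[Mg]Br | starting material
12 | cyclopentanol, C1–OH trans to C5 vinyl, vinyl cis to C2 side chain and C3–OTBS | COc1ccc(COC[C@@H](CCC=C(C)C)[C@H]2[C@@H](O[Si](C)(C)C(C)(C)C)C[C@@H](C=C)[C@@H]2O)cc1 | intermediate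
13 | 2-(side chain)-3-silyloxy-5-vinylcyclopentanone | COc1ccc(COC[C@@H](CCC=C(C)C)[C@H]2[C@@H](O[Si](C)(C)C(C)(C)C)C[C@@H](C=C)C2=O)cc1 | intermediate
14 | lithium dienolate of 13 (C1(OLi)=C5) | COc1ccc(COC[C@@H](CCC=C(C)C)[C@H]2[C@@H](O[Si](C)(C)C(C)(C)C)CC(C=C)=C2O[Li])cc1 | intermediate
15 | 5-methyl-5-vinylcyclopentanone, methyl trans and vinyl cis to the C2 side chain | COc1ccc(COC[C@@H](CCC=C(C)C)[C@H]2[C@@H](O[Si](C)(C)C(C)(C)C)C[C@@](C)(C=C)C2=O)cc1 | intermediate
16 | (1S,2S,3S,5S)-3-(TBS-oxy)-2-[(2S)-1-(4-methoxybenzyloxy)-6-methylhept-5-en-2-yl]-5-methyl-1,5-divinylcyclopentan-1-ol | COc1ccc(COC[C@@H](CCC=C(C)C)[C@H]2[C@@H](O[Si](C)(C)C(C)(C)C)C[C@@](C)(C=C)[C@]2(O)C=C)cc1 | intermediate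
17 | potassium alkoxide of 16 | COc1ccc(COC[C@@H](CCC=C(C)C)[C@H]2[C@@H](O[Si](C)(C)C(C)(C)C)C[C@@](C)(C=C)[C@]2(O[K])C=C)cc1 | intermediate
18 | potassium C1(OK)=C9 enolate of 19 (enolate geometry not specified) | COc1ccc(COC[C@@H](CCC=C(C)C)[C@H]2[C@@H](O[Si](C)(C)C(C)(C)C)C/C(C)=C/CCC=C2O[K])cc1 | intermediate
19 | (E)-cyclonon-5-enone, C1 ketone, C2 side chain, C3–OTBS, C5 methyl | COc1ccc(COC[C@@H](CCC=C(C)C)[C@H]2[C@@H](O[Si](C)(C)C(C)(C)C)C/C(C)=C/CCCC2=O)cc1 | intermediate
20 | lithium C1(OLi)=C9 enolate of 19 | COc1ccc(COC[C@@H](CCC=C(C)C)[C@H]2[C@@H](O[Si](C)(C)C(C)(C)C)C/C(C)=C/CCC=C2O[Li])cc1 | intermediate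
21 | C1(OTMS)=C9 silyl enol ether of 19 | COc1ccc(COC[C@@H](CCC=C(C)C)[C@H]2[C@@H](O[Si](C)(C)C(C)(C)C)C/C(C)=C/CCC=C2O[Si](C)(C)C)cc1 | intermediate
22 | cyclonona-5,8-dienone (C8=C9 ring-cis, C5=C6 E) | COc1ccc(COC[C@@H](CCC=C(C)C)[C@H]2[C@@H](O[Si](C)(C)C(C)(C)C)C/C(C)=C/C/C=C\C2=O)cc1 | intermediate
23 | C9-(hydroxymethyl) enone | COc1ccc(COC[C@@H](CCC=C(C)C)[C@H]2[C@@H](O[Si](C)(C)C(C)(C)C)C/C(C)=C/C/C=C(/CO)C2=O)cc1 | intermediate
24 | C12–OTES enone | COc1ccc(COC[C@@H](CCC=C(C)C)[C@H]2[C@@H](O[Si](C)(C)C(C)(C)C)C/C(C)=C/C/C=C(/CO[Si](CC)(CC)CC)C2=O)cc1 | intermediate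
25 | C1-methylene diene | COc1ccc(COC[C@@H](CCC=C(C)C)[C@H]2[C@@H](O[Si](C)(C)C(C)(C)C)C/C(C)=C/C/C=C(/CO[Si](CC)(CC)CC)C2=C)cc1 | intermediate
26 | B-(C10-alkyl)-9-BBN adduct | COc1ccc(COC[C@@H](CCC=C(C)C)[C@H]2[C@@H](O[Si](C)(C)C(C)(C)C)C/C(C)=C/C/C=C(/CO[Si](CC)(CC)CC)[C@@H]2CB3C4CCCC3CCC4)cc1 | intermediate
27 | (1R)-C10 alcohol | COc1ccc(COC[C@@H](CCC=C(C)C)[C@H]2[C@@H](O[Si](C)(C)C(C)(C)C)C/C(C)=C/C/C=C(/CO[Si](CC)(CC)CC)[C@@H]2CO)cc1 | intermediate
28 | C10,C12-bis-TES ether | COc1ccc(COC[C@@H](CCC=C(C)C)[C@H]2[C@@H](O[Si](C)(C)C(C)(C)C)C/C(C)=C/C/C=C(/CO[Si](CC)(CC)CC)[C@@H]2CO[Si](CC)(CC)CC)cc1 | intermediate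
29 | C11 alcohol | OC[C@@H](CCC=C(C)C)[C@H]1[C@@H](O[Si](C)(C)C(C)(C)C)C/C(C)=C/C/C=C(/CO[Si](CC)(CC)CC)[C@@H]1CO[Si](CC)(CC)CC | intermediate
30 | C11 acetate | CC(=O)OC[C@@H](CCC=C(C)C)[C@H]1[C@@H](O[Si](C)(C)C(C)(C)C)C/C(C)=C/C/C=C(/CO[Si](CC)(CC)CC)[C@@H]1CO[Si](CC)(CC)CC | intermediate
31 | C10,C12-diol with C11–OAc and C3–OTBS | CC(=O)OC[C@@H](CCC=C(C)C)[C@H]1[C@@H](O[Si](C)(C)C(C)(C)C)C/C(C)=C/C/C=C(/CO)[C@@H]1CO | intermediate
32 | C3-O-TBS ether of the target | CC(=O)OC[C@@H](CCC=C(C)C)[C@H]1[C@@H](O[Si](C)(C)C(C)(C)C)C/C(C)=C/C/C=C(/C=O)[C@@H]1C=O | intermediate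
33 | CNP0284729.1 | CC(=O)OC[C@@H](CCC=C(C)C)[C@H]1[C@@H](O)C/C(C)=C/C/C=C(/C=O)[C@@H]1C=O | target

**Step count**
Total steps: 23. Longest linear sequence: 23 steps (from 1).

**Steps most likely to fail**

Step 11 (ring expansion). The naked alkoxide may cleave the C1–C5 bond heterolytically (retro-allylation) and reclose unselectively, or react through a boat-like array and erode the E selectivity. The cis-1,3 silyl group on C3 may migrate to the C1 oxygen, or silanolate may be lost by β-elimination once proton transfer moves the enolate to C2. Fallback, setting out from 16: the tertiary alcohol is silylated (TMSOTf, Et3N, CH2Cl2, −78 °C) to the trimethylsilyl ether of the divinylcarbinol F1. This is heated in a sealed tube (toluene, N,O-bis(trimethylsilyl)acetamide as acid scavenger, about 200 °C), so that the neutral siloxy-Cope rearrangement, free of charged intermediates, gives the C1(OTMS)=C9 silyl enol ether directly. The route is rejoined at 21, bypassing steps 11 and 12.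

Step 14 (hydroxymethylation). Conjugate addition of the amine catalyst to the twisted, β-substituted nine-membered enone may be too slow or too reversible for the aldol step to compete, and prolonged exposure to base may cause β-elimination of the C3 silyloxy group. Fallback, setting out from 19: the kinetic C9 enolate (LDA, THF, −78 °C) is selenenylated with PhSeBr to the α-phenylselanyl ketone F2. A second deprotonation at the selenium-bearing C9 (LDA, −78 °C) and addition of monomeric formaldehyde gives the α-hydroxymethyl-α-phenylselanyl ketone F3. Oxidation (H2O2, pyridine, CH2Cl2, 0 °C) gives the selenoxide F4, which undergoes syn-elimination toward C8, away from the oxygenated C12. The route is rejoined at 23, bypassing steps 12–14.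

Step 17 (hydroboration). Hydride may be delivered to the other face of C1, because the facial preference rests on a single conformational model of the nine-membered diene; by analogy with 2-substituted methylenecycloalkanes the opposite face could well be favoured. Hydroboration of the strained E C5=C6 olefin may also compete. Fallback, setting out from 25 and switching from kinetic to thermodynamic control: the hydroboration product with the wrong configuration, the C1 epimer of alcohol 27 F5, is oxidised (Dess–Martin periodinane, NaHCO3) to the C1-epimeric C10 aldehyde F6. Brief treatment with catalytic DBU (CH2Cl2, 0 °C) equilibrates the α-centre toward the aldehyde with the target C1 configuration F7, in which the formyl group is anti to C3 across the C1–C2 bond; this preference is expected to be modest, so the epimers may need separation. Reduction (NaBH4, MeOH, 0 °C) returns the route at 27.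

**Further compounds**
F1 | step 11 | trimethylsilyl ether of 16 | COc1ccc(COC[C@@H](CCC=C(C)C)[C@H]2[C@@H](O[Si](C)(C)C(C)(C)C)C[C@@](C)(C=C)[C@]2(O[Si](C)(C)C)C=C)cc1
F2 | step 14 | C9-phenylselanyl derivative of 19 | COc1ccc(COC[C@@H](CCC=C(C)C)[C@H]2[C@@H](O[Si](C)(C)C(C)(C)C)C/C(C)=C/CCC([Se]c3ccccc3)C2=O)cc1
F3 | step 14 | C9-hydroxymethyl-C9-phenylselanyl ketone | COc1ccc(COC[C@@H](CCC=C(C)C)[C@H]2[C@@H](O[Si](C)(C)C(C)(C)C)C/C(C)=C/CCC(CO)([Se]c3ccccc3)C2=O)cc1
F4 | step 14 | selenoxide of F3 | COc1ccc(COC[C@@H](CCC=C(C)C)[C@H]2[C@@H](O[Si](C)(C)C(C)(C)C)C/C(C)=C/CCC(CO)([Se](=O)c3ccccc3)C2=O)cc1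
F5 | step 17 | C1 epimer of alcohol 27 | COc1ccc(COC[C@@H](CCC=C(C)C)[C@H]2[C@@H](O[Si](C)(C)C(C)(C)C)C/C(C)=C/C/C=C(/CO[Si](CC)(CC)CC)[C@H]2CO)cc1
F6 | step 17 | C1-epimeric C10 aldehyde | COc1ccc(COC[C@@H](CCC=C(C)C)[C@H]2[C@@H](O[Si](C)(C)C(C)(C)C)C/C(C)=C/C/C=C(/CO[Si](CC)(CC)CC)[C@H]2C=O)cc1
F7 | step 17 | C10 aldehyde with the target C1 configuration | COc1ccc(COC[C@@H](CCC=C(C)C)[C@H]2[C@@H](O[Si](C)(C)C(C)(C)C)C/C(C)=C/C/C=C(/CO[Si](CC)(CC)CC)[C@@H]2C=O)cc1
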